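The numbers in the tables come from a simulation on assumed constants; noise was put on by code.

If a flat stretch in a run is to mean equilibrium, the flask must first have travelled there, so watch how each run arrives.

| flask | G | D | temperature | remark | time |
|---|---|---|---|---|---|
| teal | 0.0010 M | 0.0040 µM | 18 °C | run made earlier |  |
| violet | 0.0010 M | 0.0059 µM | 45 °C | run made earlier |  |
| blue | 0.0015 M | 0.0079 µM | 18 °C | run made earlier |  |
| north-east | 0.0010 M | 0.0079 µM | 55 °C |  | 4.0 min |
| east | 0.0010 M | 0.0079 µM | 30 °C |  | 4.0 min |
| south-west | 0.0010 M | 0.0079 µM | 5 °C |  | 4.0 min |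

- teal (time / min: X / %): 1.33: 58; 4.00: 47; 6.00: 44; 10.0: 42; 15.0: 45; 20.0: 45; 25.0: 45
- violet (time / min: X / %): 0.833: 24; 1.50: 22; 2.50: 22; 4.00: 23; 5.00: 20; 6.00: 22
- blue (time / min: X / %): 2.00: 48; 6.00: 43; 12.0: 45; 20.0: 42; 25.0: 42

(scatter of a reading: 1.5 percentage points)

* the flask that comes out highest in amount of X, in percent of the G charged, or "all alike" when all lie within 1.5 percentage points (north-east / east / south-west / all alike)
* X at the end, in percent of the G charged, north-east
* X at the end, in percent of the G charged, east
* X at the end, in percent of the G charged, south-west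



In the first minutes of the teal flask, the enzyme D turns G into X, which reads 58% at 1.33 min. In the middle, X falls to 47% at 4.00 min, so something takes X away after it is made. At the end it reads 45%. That is the shape of an approach to equilibrium. The violet flask shows no such middle: X reads 24% at 0.833 min and stays near 22% up to 6.00 min. My own reading is that D stopped in the violet flask, so I follow one D and count:

violet: 22% of 0.0010 M G, over 0.0059 µM D, gives 37300

Call this reading N, the turnover capacity, meaning the X made per D charged before D stops (the total turnover number). Set it against the load L, the G charged per D charged: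

new flasks: L = 0.0010 M / 0.0079 µM = 1.27 × 10⁵

teal, by 1.33 min: N is at least 1.45 × 10⁵

So at 18 °C the teal N exceeds L, while the violet N falls short of it. North-east is hotter than the violet flask, so I expect its X below 29.5%. For east I have no ceiling from N, and I do not take the violet reading as an equilibrium.

The forecast gives 17%, 33% and 63% for north-east, east and south-west, with south-west highest, holding that “the plateau looks like a true equilibrium that favours X less on warming”.

    D → J (k = 9.80 × 10⁻⁴ s⁻¹, Ea = 261 kJ mol⁻¹)
    G + D → X + D, rate k2*[G]*[D]/(1 + ([G]/Km2) + ([G]/Ksi2)^2) (0.0580 mM, 0.310 mM, k = 1.10 × 10⁸ M⁻¹ s⁻¹, Ea = 12.0 kJ mol⁻¹)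
    X ⇌ Q (K = 0.330, k = 0.0350 s⁻¹, Ea = 73.0 kJ mol⁻¹, ΔH = −68.0 kJ mol⁻¹)
    2 G → Z (k = 7.60 M⁻¹ s⁻¹, Ea = 53.0 kJ mol⁻¹)
    (constants at 30 °C)

East comes out highest, with 1.62% in north-east, 66.0% in east and 57.7% in south-west. With the step from D to J struck out, north-east gives 68.8%. North-east holds 2050 X per D charged, less than the violet N of 37300.

Now take the flask like east run at 15 °C. Its load L of 1.27 × 10⁵ is below the lower bound of 1.45 × 10⁵ read in the teal flask, and it runs colder than the teal flask, so I expect D to outlast the charge. It ends with G at 0%, D at 99.9% of its charge and X at 42.9%.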